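**Plan**

- Retrosynthetic cuts, in order: the C8 O–acetyl bond; the pyran O2–C3 bond (alkyne hydroalkoxylation); the C4–C4a bond (Sonogashira coupling of a C4a enol triflate with a C11 dienyne); the C8a–C1 bond (alkylation of a C4a/C6 dione); the C7–O and C8–O bonds (syn-dihydroxylation of a C7=C8 enone); last, the C4a–O bond back to an isopropenyl group.
- Enabling feature: the carbocycle C4a–C5–C6–C7–C8–C8a is the ring of (R)-carvone. The C6 ketone and C7 methyl are carvone's carbonyl and methyl, C7=C8 is its enone alkene, and C4a, para to C7, is its isopropenyl-bearing stereocentre. Because C4a is sp2 in the target, that stereocentre can steer the diol and then be oxidised away.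
- Forward order: the carbocycle comes from carvone; Criegee excision turns isopropenyl into a C4a acetoxy group; dihydroxylation sets C7/C8; the C4a oxygen becomes a ketone; C1 is added at C8a; the side chain (from (S)-2-methylbutan-1-ol by two olefinations) is joined at C4a; the pyran ring, the only ring made, closes last by 6-endo-dig O2–C3 formation.
- Stereochemistry: C7 and C8 from syn-addition anti to the carvone-derived C4a oxygen; C8a from alkylation anti to the C8 oxygen (also the more stable epimer); the side-chain centre from the chiral-pool alcohol; both E alkenes from stabilised-ylide and phosphonate olefinations.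

Key step: step 2

Remark: target positions use isochromene numbering (C1 = OCH2, O2, C3, C4, C4a, C5, C6 = ketone, C7, C8, C8a). Monocyclic intermediates are numbered as cyclohexanones from the carvone carbonyl, so that their C1, C2, C3, C4, C5, C6 become C6, C7, C8, C8a, C4a, C5 of the target. The target SMILES is read as 7R,8R,8aR with an S side-chain centre and two E alkenes.

**Route**

Step 1
Reactants: 1 (R)-(−)-carvone
Product: 4 (R)-5-acetoxy-2-methylcyclohex-2-en-1-one, via methoxy hydroperoxide 2 (not isolated), via peroxyacetate 3 (not isolated)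
Conditions: O3, CH2Cl2/MeOH, −78 °C; then Ac2O, pyridine, DMAP (cat.), CH2Cl2, 0 °C → rt
Reagents that add atoms: ozone [O-][O+]=O; methanol CO
Why: Ozone attacks the electron-rich 1,1-disubstituted alkene rather than the electron-poor enone alkene, methanol traps the carbonyl oxide as methoxy hydroperoxide 2, and its peroxyacetate 3 undergoes Criegee rearrangement in which the ring carbon migrates to oxygen with retention, so that the acetyl group of 4 is the former isopropenyl C–CH3 unit (ring-bound oxygen from ozone, carbonyl oxygen from methanol after loss of methyl acetate) and the carvone stereocentre is carried over unchanged.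

Step 2
Reactants: 4 (R)-5-acetoxy-2-methylcyclohex-2-en-1-one
Product: 5 (2R,3R,5R)-5-acetoxy-2,3-dihydroxy-2-methylcyclohexan-1-one
Conditions: OsO4 (cat.), NMO, citric acid, t-BuOH/H2O (1:1), rt
Reagents that add atoms: osmium tetroxide O=[Os](=O)(=O)=O; N-methylmorpholine N-oxide C[N+]1([O-])CCOCC1; water O
Why: OsO4 adds suprafacially to the C2=C3 enone alkene (the future C7=C8 bond) in a concerted [3+2] cycloaddition and the resulting hexavalent osmium glycolate is hydrolysed to the cis-diol while NMO returns the metal to its octavalent state, the citric acid buffer accelerating turnover on this electron-poor trisubstituted alkene and neutralising N-methylmorpholine so that the β-acetoxy ketone does not eliminate. The closest known reaction type is the substrate-controlled catalytic osmium syn-dihydroxylation of 2-methyl-5-substituted cyclohex-2-enones. No ring is closed; the two new bonds are C7–O and C8–O. Both new stereocentres are set together, their cis relationship by the syn mechanism and their absolute sense by the C5 acetoxy stereocentre (future C4a): in the half-chair enone this oxygen substituent can sit pseudo-axially at little cost because both 1,3-related ring atoms are sp2, where it lies over the C3 terminus of the alkene, so the oxidant should approach the opposite face and give the 2R,3R diol anti to the acetate. The only selectivity required is facial, since the isopropenyl alkene is already gone and the enone alkene is the sole site of oxidation, and it is secured by that single carvone-derived centre, which is later oxidised to the sp2 C4a.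

Step 3
Reactants: 5 (2R,3R,5R)-5-acetoxy-2,3-dihydroxy-2-methylcyclohexan-1-one
Product: 6 (2R,3R,5R)-5-acetoxy-2,3-(isopropylidenedioxy)-2-methylcyclohexan-1-one
Conditions: Me2C(OMe)2, PPTS (cat.), acetone, rt
Reagents that add atoms: 2,2-dimethoxypropane COC(C)(C)OC
Why: Acid-catalysed transacetalisation (isopropylidene acetal formation) closes the dioxolane on the cis-2,3-diol, the only diol pair that can bridge because the C5 oxygen is trans to both hydroxyls, and touches no stereocentre.

Step 4
Reactants: 6 (2R,3R,5R)-5-acetoxy-2,3-(isopropylidenedioxy)-2-methylcyclohexan-1-one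
Product: 7 (2S,3R,5S)-2,3-(isopropylidenedioxy)-2-methylcyclohexane-1,5-diol (C1 epimers; C2 and C5 descriptors change by priority only)
Conditions: LiAlH4, THF, 0 °C
Reagents that add atoms: none
Why: LiAlH4 reduces the ketone to an alkoxide before it cleaves the acetate (hydride reduction of ketone and ester), so the acetate is removed without a β-acetoxy ketone ever meeting a base that could trigger E1cB elimination, and the new C1 carbinol centre is left as an epimer mixture because it is oxidised again in step 5.

Step 5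
Reactants: 7 (2S,3R,5S)-2,3-(isopropylidenedioxy)-2-methylcyclohexane-1,5-diol
Product: 8 (2R,3R)-2,3-(isopropylidenedioxy)-2-methylcyclohexane-1,5-dione
Conditions: IBX (3 equiv), EtOAc, 75 °C
Reagents that add atoms: none
Why: IBX oxidation of secondary alcohols converts the 1,3-diol through the β-hydroxy ketone into the β-diketone and is known to stop at that stage, while the two remaining stereocentres (C2 quaternary, C3 not α to a carbonyl) cannot epimerise.

Step 6
Reactants: 8 (2R,3R)-2,3-(isopropylidenedioxy)-2-methylcyclohexane-1,5-dione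
Product: 9 (2R,3R,4R)-2,3-(isopropylidenedioxy)-4-[(4-methoxybenzyloxy)methyl]-2-methylcyclohexane-1,5-dione
Conditions: LiN(i-Pr)2 (2.3 equiv), THF/HMPA, −78 °C; then 4-MeOC6H4CH2OCH2Cl (freshly prepared), −78 → −30 °C; aq. NH4Cl
Reagents that add atoms: 4-methoxybenzyl chloromethyl ether COc1ccc(COCCl)cc1
Why: γ-Alkylation of a β-diketone dianion: the first equivalent of base gives the C6-centred enolate, the second can only remove a C4 proton because C2 is quaternary, and the more nucleophilic terminal carbanion is C-alkylated by the chloromethyl ether on the convex face anti to the adjacent acetonide oxygen, setting C4 (future C8a) trans to the C3 oxygen, which is also the more stable epimer of this enolisable centre.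

Step 7
Reactants: 9 (2R,3R,4R)-2,3-(isopropylidenedioxy)-4-[(4-methoxybenzyloxy)methyl]-2-methylcyclohexane-1,5-dione
Product: 10 (2R,3R,4R)-2,3-(isopropylidenedioxy)-4-[(4-methoxybenzyloxy)methyl]-2-methyl-5-(trifluoromethanesulfonyloxy)cyclohex-5-en-1-one
Conditions: Tf2O, 2,6-lutidine, CH2Cl2, −78 °C
Reagents that add atoms: trifluoromethanesulfonic anhydride O=S(=O)(OS(=O)(=O)C(F)(F)F)C(F)(F)F
Why: Enol triflate formation by O-sulfonylation of the dione enolate is expected at the C5 oxygen, flanked by a tertiary carbon, and not at the C1 oxygen, which is screened by the quaternary C2 centre and made less electron-rich by its α-oxygen, so the ketone remains at the future C6 and the leaving group sits on the future C4a.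

Step 8
Reactants: 11 (S)-2-methylbutan-1-ol
Product: 13 (2E,4S)-2,4-dimethylhex-2-enal, via (S)-2-methylbutanal 12 (not isolated)
Conditions: TEMPO (cat.), PhI(OAc)2, CH2Cl2, rt; then Ph3P=C(CH3)CHO, toluene, 90 °C (sealed vessel)
Reagents that add atoms: 2-(triphenylphosphoranylidene)propanal CC(C=O)=P(c1ccccc1)(c1ccccc1)c1ccccc1
Why: TEMPO/PhI(OAc)2 oxidation gives the α-chiral aldehyde under weakly acidic, non-enolising conditions and the Wittig reaction with the formyl-stabilised ylide in the same flask forms the E-trisubstituted enal (stabilised-ylide selectivity) without isolating the volatile, racemisation-prone aldehyde.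

Step 9
Reactants: 13 (2E,4S)-2,4-dimethylhex-2-enal
Product: 14 trimethyl[(3E,5E,7S)-5,7-dimethylnona-3,5-dien-1-yn-1-yl]silane
Conditions: (EtO)2P(O)CH2C≡CSiMe3, NaN(SiMe3)2, THF, −78 °C → rt
Reagents that add atoms: diethyl [3-(trimethylsilyl)prop-2-yn-1-yl]phosphonate CCOP(=O)(CC#C[Si](C)(C)C)OCC
Why: Horner–Wadsworth–Emmons olefination with the propargylic phosphonate anion gives the E-enyne through the usual reversible addition and syn-elimination of stabilised phosphonate carbanions, and adding the enal to the preformed anion at −78 °C avoids γ-deprotonation next to the stereocentre.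

Step 10
Reactants: 14 trimethyl[(3E,5E,7S)-5,7-dimethylnona-3,5-dien-1-yn-1-yl]silane
Product: 15 (3E,5E,7S)-5,7-dimethylnona-3,5-dien-1-yne
Conditions: K2CO3 (cat.), MeOH, rt
Reagents that add atoms: none
Why: Base-catalysed methanolysis of the alkynyl C–Si bond (protodesilylation) is specific for the silylalkyne and leaves the diene and the allylic stereocentre untouched.

Step 11
Reactants: 10 (2R,3R,4R)-2,3-(isopropylidenedioxy)-4-[(4-methoxybenzyloxy)methyl]-2-methyl-5-(trifluoromethanesulfonyloxy)cyclohex-5-en-1-one; 15 (3E,5E,7S)-5,7-dimethylnona-3,5-dien-1-yne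
Product: 16 (2R,3R,4R)-5-[(3E,5E,7S)-5,7-dimethylnona-3,5-dien-1-yn-1-yl]-2,3-(isopropylidenedioxy)-4-[(4-methoxybenzyloxy)methyl]-2-methylcyclohex-5-en-1-one
Conditions: PdCl2(PPh3)2 (cat.), CuI (cat.), Et3N, THF, rt
Reagents that add atoms: none
Why: Sonogashira coupling: the β-triflyloxy enone adds oxidatively to zerovalent palladium generated in situ from PdCl2(PPh3)2, the copper acetylide of 15 transmetallates and reductive elimination forms the C4–C4a bond at room temperature, a tertiary amine being chosen so that no amine displaces the vinylogous triflate.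

Step 12
Reactants: 16 (2R,3R,4R)-5-[(3E,5E,7S)-5,7-dimethylnona-3,5-dien-1-yn-1-yl]-2,3-(isopropylidenedioxy)-4-[(4-methoxybenzyloxy)methyl]-2-methylcyclohex-5-en-1-one
Product: 17 (2R,3R,4R)-5-[(3E,5E,7S)-5,7-dimethylnona-3,5-dien-1-yn-1-yl]-4-(hydroxymethyl)-2,3-(isopropylidenedioxy)-2-methylcyclohex-5-en-1-one
Conditions: DDQ, CH2Cl2/pH 7 buffer, 0 °C
Reagents that add atoms: none
Why: Oxidative cleavage of the p-methoxybenzyl ether by DDQ (electron transfer from the electron-rich arene, then hydrolysis of the benzylic oxocarbenium ion) is fast at 0 °C and should spare the carbonyl-conjugated, electron-poor polyene and the acetonide.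

Step 13
Reactants: 17 (2R,3R,4R)-5-[(3E,5E,7S)-5,7-dimethylnona-3,5-dien-1-yn-1-yl]-4-(hydroxymethyl)-2,3-(isopropylidenedioxy)-2-methylcyclohex-5-en-1-one
Product: 18 (7R,8R,8aR)-3-[(1E,3E,5S)-3,5-dimethylhepta-1,3-dien-1-yl]-7,8-(isopropylidenedioxy)-7-methyl-1,7,8,8a-tetrahydro-6H-isochromen-6-one
Conditions: Ph3PAuNTf2 (cat.), CH2Cl2, rt
Reagents that add atoms: none
Why: Gold-catalysed intramolecular alkyne hydroalkoxylation closes the pyran ring 6-endo-dig because the hydroxyl adds to C3, the δ-carbon of the ynenone and the alkyne terminus that best carries positive charge next to the dienyl group, rather than to C4 (5-exo), and protodeauration then delivers the dienol ether while the acetonide keeps the C8 oxygen from competing.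

Step 14
Reactants: 18 (7R,8R,8aR)-3-[(1E,3E,5S)-3,5-dimethylhepta-1,3-dien-1-yl]-7,8-(isopropylidenedioxy)-7-methyl-1,7,8,8a-tetrahydro-6H-isochromen-6-one
Product: 19 (7R,8R,8aR)-3-[(1E,3E,5S)-3,5-dimethylhepta-1,3-dien-1-yl]-7,8-dihydroxy-7-methyl-1,7,8,8a-tetrahydro-6H-isochromen-6-one
Conditions: TFA/H2O (9:1), 0 °C
Reagents that add atoms: none
Why: Acid-catalysed hydrolysis of the isopropylidene acetal frees the cis-diol, and the dienol ether is expected to survive brief cold aqueous acid because it is a doubly vinylogous ester whose protonation is reversible and whose C1 and C8a carbons are sp3.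

Step 15
Reactants: 19 (7R,8R,8aR)-3-[(1E,3E,5S)-3,5-dimethylhepta-1,3-dien-1-yl]-7,8-dihydroxy-7-methyl-1,7,8,8a-tetrahydro-6H-isochromen-6-one
Product: 20 (7R,8R,8aR)-3-[(1E,3E,5S)-3,5-dimethylhepta-1,3-dien-1-yl]-7-hydroxy-7-methyl-6-oxo-1,7,8,8a-tetrahydro-6H-isochromen-8-yl acetate (the target)
Conditions: Ac2O, pyridine, DMAP (cat.), CH2Cl2, 0 °C
Reagents that add atoms: acetic anhydride CC(=O)OC(C)=O
Why: Acylation with Ac2O/pyridine (DMAP catalysis) is selective for the secondary C8 hydroxyl over the tertiary C7 hydroxyl on steric grounds, and the weak base does not deprotonate C8a, so the three ring stereocentres are retained.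

**Compound list**

1 | (R)-(−)-carvone | CC1=CC[C@H](CC1=O)C(C)=C | starting material
2 | (5R)-5-(1-hydroperoxy-1-methoxyethyl)-2-methylcyclohex-2-en-1-one (epimers at the peroxy carbon) | CC1=CC[C@H](CC1=O)C(C)(OC)OO | intermediate
3 | 1-methoxy-1-[(1R)-4-methyl-5-oxocyclohex-3-en-1-yl]ethyl peroxyacetate | CC1=CC[C@H](CC1=O)C(C)(OC)OOC(C)=O | intermediate
4 | (R)-5-acetoxy-2-methylcyclohex-2-en-1-one | CC1=CC[C@H](CC1=O)OC(C)=O | intermediate
5 | (2R,3R,5R)-5-acetoxy-2,3-dihydroxy-2-methylcyclohexan-1-one | CC(=O)O[C@H]1CC(=O)[C@](C)(O)[C@H](O)C1 | intermediate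
6 | (2R,3R,5R)-5-acetoxy-2,3-(isopropylidenedioxy)-2-methylcyclohexan-1-one | CC(=O)O[C@H]1CC(=O)[C@]2(C)OC(C)(C)O[C@@H]2C1 | intermediate
7 | (2S,3R,5S)-2,3-(isopropylidenedioxy)-2-methylcyclohexane-1,5-diol, C1 epimers | O[C@H]1CC(O)[C@]2(C)OC(C)(C)O[C@@H]2C1 | intermediate
8 | (2R,3R)-2,3-(isopropylidenedioxy)-2-methylcyclohexane-1,5-dione | O=C1CC(=O)[C@]2(C)OC(C)(C)O[C@@H]2C1 | intermediate
9 | (2R,3R,4R)-2,3-(isopropylidenedioxy)-4-[(4-methoxybenzyloxy)methyl]-2-methylcyclohexane-1,5-dione | O=C1CC(=O)[C@]2(C)OC(C)(C)O[C@@H]2[C@H]1COCc1ccc(OC)cc1 | intermediate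
10 | (2R,3R,4R)-2,3-(isopropylidenedioxy)-4-[(4-methoxybenzyloxy)methyl]-2-methyl-5-(trifluoromethanesulfonyloxy)cyclohex-5-en-1-one | FC(F)(F)S(=O)(=O)OC1=CC(=O)[C@]2(C)OC(C)(C)O[C@@H]2[C@H]1COCc1ccc(OC)cc1 | intermediate
11 | (S)-2-methylbutan-1-ol | CC[C@H](C)CO | starting material
12 | (S)-2-methylbutanal | CC[C@H](C)C=O | intermediate
13 | (2E,4S)-2,4-dimethylhex-2-enal | CC[C@H](C)/C=C(C)/C=O | intermediate
14 | trimethyl[(3E,5E,7S)-5,7-dimethylnona-3,5-dien-1-yn-1-yl]silane | CC[C@H](C)/C=C(C)/C=C/C#C[Si](C)(C)C | intermediate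
15 | (3E,5E,7S)-5,7-dimethylnona-3,5-dien-1-yne | CC[C@H](C)/C=C(C)/C=C/C#C | intermediate
16 | (2R,3R,4R)-5-[(3E,5E,7S)-5,7-dimethylnona-3,5-dien-1-yn-1-yl]-2,3-(isopropylidenedioxy)-4-[(4-methoxybenzyloxy)methyl]-2-methylcyclohex-5-en-1-one | CC[C@H](C)/C=C(C)/C=C/C#CC1=CC(=O)[C@]2(C)OC(C)(C)O[C@@H]2[C@H]1COCc1ccc(OC)cc1 | intermediate
17 | (2R,3R,4R)-5-[(3E,5E,7S)-5,7-dimethylnona-3,5-dien-1-yn-1-yl]-4-(hydroxymethyl)-2,3-(isopropylidenedioxy)-2-methylcyclohex-5-en-1-one | CC[C@H](C)/C=C(C)/C=C/C#CC1=CC(=O)[C@]2(C)OC(C)(C)O[C@@H]2[C@H]1CO | intermediate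
18 | (7R,8R,8aR)-3-[(1E,3E,5S)-3,5-dimethylhepta-1,3-dien-1-yl]-7,8-(isopropylidenedioxy)-7-methyl-1,7,8,8a-tetrahydro-6H-isochromen-6-one | CC[C@H](C)/C=C(C)/C=C/C1=CC2=CC(=O)[C@]3(C)OC(C)(C)O[C@@H]3[C@H]2CO1 | intermediate
19 | (7R,8R,8aR)-3-[(1E,3E,5S)-3,5-dimethylhepta-1,3-dien-1-yl]-7,8-dihydroxy-7-methyl-1,7,8,8a-tetrahydro-6H-isochromen-6-one | CC[C@H](C)/C=C(C)/C=C/C1=CC2=CC(=O)[C@](C)(O)[C@H](O)[C@H]2CO1 | intermediate
20 | (7R,8R,8aR)-3-[(1E,3E,5S)-3,5-dimethylhepta-1,3-dien-1-yl]-7-hydroxy-7-methyl-6-oxo-1,7,8,8a-tetrahydro-6H-isochromen-8-yl acetate | CC[C@H](C)/C=C(C)/C=C/C1=CC2=CC(=O)[C@](C)(O)[C@H](OC(C)=O)[C@H]2CO1 | target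

**Step count and risks**

Total step count: 15. Longest linear sequence: 12 steps (steps 1–7 and 11–15, from 1); the side chain takes 3 steps (8–10) before the coupling.

Steps most likely to fail:

Step 6. The dianion places carbanion character at C4, next to the C3 acetonide oxygen, so β-elimination with opening of the dioxolane may compete. The hard chloromethyl ether may also O-alkylate, or approach syn to the acetonide. The fallback sets out from 8 and returns at 9. Soft double enolisation of 8 (TMSOTf, Et3N, CH2Cl2, 0 °C) should give (5R,6R)-5,6-(isopropylidenedioxy)-5-methyl-2,4-bis(trimethylsilyloxy)cyclohexa-1,3-diene F6. Its terminal diene carbon is then alkylated with 4-methoxybenzyl chloromethyl ether under ZnBr2 catalysis (Lewis-acid alkylation of a silyl enol ether by an α-chloro ether, Mukaiyama type), again on the face anti to the acetonide. Mild aqueous work-up removes the remaining silyl group and gives 9 without any strongly basic carbanion β to the acetonide oxygen.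

Step 2. Facial selectivity may erode through osmylation syn to the small, conformationally mobile acetoxy group. Acetic acid may also be lost from the β-acetoxy ketone during a slow oxidation. The fallback sets out from 4 and returns at 8. Acid-catalysed methanolysis of 4 (AcCl in MeOH, 0 °C) gives (R)-5-hydroxy-2-methylcyclohex-2-en-1-one F1. Silylation (TBDPSCl, imidazole, DMF) gives (R)-5-(tert-butyldiphenylsilyloxy)-2-methylcyclohex-2-en-1-one F2, whose bulky silyloxy group screens one face much more strongly. The same OsO4/NMO/citric acid dihydroxylation then gives (2R,3R,5R)-5-(tert-butyldiphenylsilyloxy)-2,3-dihydroxy-2-methylcyclohexan-1-one F3. Acetonide formation (Me2C(OMe)2, PPTS) gives (2R,3R,5R)-5-(tert-butyldiphenylsilyloxy)-2,3-(isopropylidenedioxy)-2-methylcyclohexan-1-one F4. HF·pyridine in THF releases (2R,3R,5R)-5-hydroxy-2,3-(isopropylidenedioxy)-2-methylcyclohexan-1-one F5 under non-basic conditions, and IBX oxidation of this β-hydroxy ketone gives 8.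

Step 7. Regiocontrol of the O-sulfonylation may be lost, because after step 6 the C5 oxygen is also flanked by a branched carbon, so triflation at the C1 oxygen would give the transposed β-triflyloxy enone. The fallback sets out from 8 and returns at 16. Triflation of 8 itself (Tf2O, 2,6-lutidine, −78 °C), where the C5 oxygen is flanked by a methylene and the bias is largest, gives (2R,3R)-2,3-(isopropylidenedioxy)-2-methyl-5-(trifluoromethanesulfonyloxy)cyclohex-5-en-1-one F7. Sonogashira coupling with 15 (PdCl2(PPh3)2, CuI, Et3N) gives (2R,3R)-5-[(3E,5E,7S)-5,7-dimethylnona-3,5-dien-1-yn-1-yl]-2,3-(isopropylidenedioxy)-2-methylcyclohex-5-en-1-one F8. Soft enolisation (TBSOTf, Et3N), possible only toward C4 because C2 is quaternary, gives the tert-butyldimethylsilyl dienol ether of this ynenone (C1(OSi)=C6 and C5=C4 in cyclohexanone numbering) F9. A ZnBr2-mediated vinylogous Mukaiyama alkylation with 4-methoxybenzyl chloromethyl ether at the γ-carbon C4, anti to the acetonide oxygen, then gives 16.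

Further compounds
F1 | step 2 | (R)-5-hydroxy-2-methylcyclohex-2-en-1-one | CC1=CC[C@H](CC1=O)O
F2 | step 2 | (R)-5-(tert-butyldiphenylsilyloxy)-2-methylcyclohex-2-en-1-one | CC1=CC[C@H](CC1=O)O[Si](c1ccccc1)(c1ccccc1)C(C)(C)C
F3 | step 2 | (2R,3R,5R)-5-(tert-butyldiphenylsilyloxy)-2,3-dihydroxy-2-methylcyclohexan-1-one | CC(C)(C)[Si](c1ccccc1)(c1ccccc1)O[C@H]1CC(=O)[C@](C)(O)[C@H](O)C1
F4 | step 2 | (2R,3R,5R)-5-(tert-butyldiphenylsilyloxy)-2,3-(isopropylidenedioxy)-2-methylcyclohexan-1-one | CC(C)(C)[Si](c1ccccc1)(c1ccccc1)O[C@H]1CC(=O)[C@]2(C)OC(C)(C)O[C@@H]2C1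
F5 | step 2 | (2R,3R,5R)-5-hydroxy-2,3-(isopropylidenedioxy)-2-methylcyclohexan-1-one | O[C@H]1CC(=O)[C@]2(C)OC(C)(C)O[C@@H]2C1
F6 | step 6 | (5R,6R)-5,6-(isopropylidenedioxy)-5-methyl-2,4-bis(trimethylsilyloxy)cyclohexa-1,3-diene | C[Si](C)(C)OC=1C=C(O[Si](C)(C)C)[C@]2(C)OC(C)(C)O[C@@H]2C=1
F7 | step 7 | (2R,3R)-2,3-(isopropylidenedioxy)-2-methyl-5-(trifluoromethanesulfonyloxy)cyclohex-5-en-1-one | FC(F)(F)S(=O)(=O)OC1=CC(=O)[C@]2(C)OC(C)(C)O[C@@H]2C1
F8 | step 7 | (2R,3R)-5-[(3E,5E,7S)-5,7-dimethylnona-3,5-dien-1-yn-1-yl]-2,3-(isopropylidenedioxy)-2-methylcyclohex-5-en-1-one | CC[C@H](C)/C=C(C)/C=C/C#CC1=CC(=O)[C@]2(C)OC(C)(C)O[C@@H]2C1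
F9 | step 7 | tert-butyldimethylsilyl dienol ether of F8 (C1(OSi)=C6 and C5=C4, cyclohexanone numbering) | CC[C@H](C)/C=C(C)/C=C/C#CC=1C=C(O[Si](C)(C)C(C)(C)C)[C@]2(C)OC(C)(C)O[C@@H]2C=1
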